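Assumption: Pseudomonas fluorescens lipase acetylates the CH2OH arm next to the (S)-carbon of the meso diol (the usual sense for this diol), and the target is the 3-acyltetronic acid tautomer system drawn in the given SMILES. TBS = tert-butyldimethylsilyl throughout.

**Retrosynthetic overview**
1. The target ⇐ its tetronate O-methyl ether with CH2OTBS in place of CO2H; the 13-membered carbocycle is closed by ring-closing metathesis (allyl on the cyclohexene + vinyl on the side chain), and the new CH=CH is then hydrogenated.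
2. Metathesis precursor ⇐ C3-lithiated spiro methyl tetronate (fragment A) + (2Z,4R,6S)-2,4,6-trimethylocta-2,7-dienal (fragment B), by addition then oxidation.
3. Fragment A ⇐ Dieckmann closure of an α-acetoxy ester ⇐ enolate hydroxylation ⇐ auxiliary-controlled Diels–Alder of an acrylimide with a (2Z,4E)-triene (Stille coupling of a stannane from ethyl but-2-ynoate with (E)-1-iodopenta-1,4-diene).
4. Fragment B ⇐ lipase desymmetrisation of meso-2,4-dimethylpentane-1,5-diol, Still–Gennari olefination, Wittig methylenation.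
5. Ring order: cyclohexene (Diels–Alder) → spirotetronate (Dieckmann) → 13-membered carbocycle (metathesis).

**Route**

Step 1
Reactants: 1 allyl bromide; 2 ethynylmagnesium bromide
Product: 3 pent-1-en-4-yne
Conditions: CuCl (5 mol %), THF, 0 °C → rt; distil
Reagents that add atoms: none
Why: Copper-catalysed alkynyl Grignard–allyl halide substitution gives the skipped enyne.

Step 2
Reactants: 3 pent-1-en-4-yne
Product: 5 (1E)-1-iodopenta-1,4-diene, via alkenylzirconocene chloride 4 (not isolated)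
Conditions: Cp2Zr(H)Cl (1.05 equiv), CH2Cl2, rt; then I2, 0 °C
Reagents that add atoms: iodine, II; Cp2Zr(H)Cl, [H][Zr](Cl)(C1C=CC=C1)C1C=CC=C1 (its zirconium stays only in 4)
Why: Hydrozirconation adds syn and anti-Markovnikov to the terminal alkyne (faster than to the alkene) and iodinolysis with retention gives the (E)-vinyl iodide.

Step 3
Reactants: 6 ethyl but-2-ynoate
Product: 7 ethyl (2E)-2-(tributylstannyl)but-2-enoate
Conditions: Bu3SnH (1.1 equiv), Pd(PPh3)4 (2 mol %), THF, 0 °C → rt
Reagents that add atoms: tributyltin hydride, CCCC[SnH](CCCC)CCCC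
Why: Pd-catalysed hydrostannation of an ynoate is a syn addition with tin α to the ester, which fixes the methyl group cis to the carbon that later becomes the carboxyl group.

Step 4
Reactants: 7 ethyl (2E)-2-(tributylstannyl)but-2-enoate
Product: 8 (2E)-2-(tributylstannyl)but-2-en-1-ol
Conditions: i-Bu2AlH (2.2 equiv), CH2Cl2, −78 °C; aqueous work-up
Reagents that add atoms: none
Why: Hydride 1,2-reduction of the ester leaves the vinylstannane and its geometry intact.

Step 5
Reactants: 8 (2E)-2-(tributylstannyl)but-2-en-1-ol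
Product: 9 tert-butyldimethyl{[(2E)-2-(tributylstannyl)but-2-en-1-yl]oxy}silane
Conditions: TBSCl, imidazole, DMF, rt
Reagents that add atoms: tert-butyldimethylsilyl chloride, CC(C)(C)[Si](C)(C)Cl
Why: Silylation of the primary alcohol gives an ether that carries the future carboxyl carbon through all basic and Lewis-acidic steps.

Step 6
Reactants: 9 stannyl TBS ether; 5 (1E)-1-iodopenta-1,4-diene
Product: 10 tert-butyl{[(2Z,3E)-2-ethylidenehepta-3,6-dien-1-yl]oxy}dimethylsilane
Conditions: Pd2(dba)3 (2.5 mol %), AsPh3 (20 mol %), CuI (10 mol %), NMP, 40 °C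
Reagents that add atoms: none
Why: Stille cross-coupling proceeds with retention at both sp2 carbons and gives the (Z,E)-diene with both terminal substituents outside the s-cis diene.

Step 7
Reactants: 11 (4S)-4-benzyl-1,3-oxazolidin-2-one; 12 acryloyl chloride
Product: 14 (4S)-3-acryloyl-4-benzyl-1,3-oxazolidin-2-one, via bromomagnesium oxazolidinide 13 (not isolated)
Conditions: MeMgBr (1.0 equiv), THF, 0 °C; then 12, −78 °C
Reagents that add atoms: methylmagnesium bromide, C[Mg]Br (its magnesium stays only in 13)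
Why: N-Acylation of the magnesium oxazolidinide gives the chiral acrylimide dienophile.

Step 8
Reactants: 10 triene; 14 acrylimide
Product: 15 (4S)-4-benzyl-3-{[(1R,2S,5S)-4-(TBSOCH2)-5-methyl-2-(prop-2-en-1-yl)cyclohex-3-en-1-yl]carbonyl}-1,3-oxazolidin-2-one
Conditions: Et2AlCl (1.4 equiv), CH2Cl2, −78 → −30 °C
Reagents that add atoms: none
Why: In this auxiliary-controlled Diels–Alder reaction the Et2AlCl-chelated s-cis acrylimide is attacked on the face opposite the benzyl group through an endo transition state, with the acyl carbon bonding to the allyl-bearing terminus (para to the CH2OTBS carbon), which sets C2 (S) and C5 (S) with acyl, allyl and methyl all cis.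

Step 9
Reactants: 15 Diels–Alder adduct
Product: 16 methyl (1R,2S,5S)-4-(TBSOCH2)-5-methyl-2-(prop-2-en-1-yl)cyclohex-3-ene-1-carboxylate
Conditions: MeOMgBr (from MeMgBr + MeOH, 1.3 equiv), MeOH/CH2Cl2, 0 °C; aqueous work-up
Reagents that add atoms: methanol, CO (delivered as methoxymagnesium bromide, CO[Mg]Br, made in the flask from MeMgBr, C[Mg]Br)
Why: Transesterification at the exocyclic imide carbonyl releases the auxiliary, and any epimerisation at C1 is irrelevant because C1 is re-set in step 10.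

Step 10
Reactants: 16 methyl ester
Product: 18 methyl (1S,2S,5S)-4-(TBSOCH2)-1-hydroxy-5-methyl-2-(prop-2-en-1-yl)cyclohex-3-ene-1-carboxylate, via potassium ester enolate 17 (not isolated)
Conditions: KN(SiMe3)2 (1.3 equiv), THF, −78 °C; then trans-3-phenyl-2-(phenylsulfonyl)oxaziridine, −78 °C; aqueous work-up
Reagents that add atoms: trans-3-phenyl-2-(phenylsulfonyl)oxaziridine, O=S(=O)(c1ccccc1)N1OC1c1ccccc1; KN(SiMe3)2, C[Si](C)(C)N([K])[Si](C)(C)C (its potassium stays only in 17)
Why: In this Davis enolate hydroxylation the planar enolate is oxidised on the ring face opposite the cis allyl and methyl groups, so OH enters trans to both and the quaternary centre (S) is set with the ester cis to the allyl group.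

Step 11
Reactants: 18 tertiary α-hydroxy ester
Product: 19 methyl (1S,2S,5S)-1-acetoxy-4-(TBSOCH2)-5-methyl-2-(prop-2-en-1-yl)cyclohex-3-ene-1-carboxylate
Conditions: Ac2O, DMAP, Et3N, CH2Cl2, 40 °C
Reagents that add atoms: acetic anhydride, CC(=O)OC(C)=O
Why: DMAP-catalysed acylation of the hindered tertiary alcohol installs the two carbons of the tetronate ring.

Step 12
Reactants: 19 α-acetoxy ester
Product: 20 (5S,6S,9S)-8-(TBSOCH2)-4-hydroxy-9-methyl-6-(prop-2-en-1-yl)-1-oxaspiro[4.5]deca-3,7-dien-2-one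
Conditions: LiN(SiMe3)2 (3 equiv), THF, −78 °C → rt; then 1 M HCl to pH 3, 0 °C
Reagents that add atoms: none
Why: Dieckmann condensation (5-exo attack of the acetate enolate on the methyl ester) forms the spirotetronic acid without touching the quaternary centre.

Step 13
Reactants: 20 spirotetronic acid
Product: 21 (5S,6S,9S)-8-(TBSOCH2)-4-methoxy-9-methyl-6-(prop-2-en-1-yl)-1-oxaspiro[4.5]deca-3,7-dien-2-one (fragment A)
Conditions: Me2SO4, K2CO3, acetone, rt
Reagents that add atoms: dimethyl sulfate, COS(=O)(=O)OC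
Why: O-Alkylation at O4 masks the tetronic acid as the methyl tetronate and makes C3 lithiation possible.

Step 14
Reactants: 22 meso-2,4-dimethylglutaric anhydride
Product: 23 (2R,4S)-2,4-dimethylpentane-1,5-diol (meso)
Conditions: LiAlH4, THF, 0 °C → reflux; aqueous work-up
Reagents that add atoms: none
Why: Hydride reduction of the anhydride gives the meso diol without touching either methyl-bearing carbon.

Step 15
Reactants: 23 meso diol
Product: 24 (2R,4S)-5-acetoxy-2,4-dimethylpentan-1-ol
Conditions: Pseudomonas fluorescens lipase, vinyl acetate, THF, rt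
Reagents that add atoms: vinyl acetate, CC(=O)OC=C
Why: Enzymatic desymmetrisation acetylates only the arm next to the (S)-carbon, which turns the meso diol into one enantiomer and fixes both methyl stereocentres of the side chain.

Step 16
Reactants: 24 monoacetate
Product: 25 (2S,4R)-2,4-dimethyl-5-oxopentyl acetate
Conditions: Dess–Martin periodinane, pyridine, CH2Cl2, 0 °C → rt
Reagents that add atoms: none
Why: Dess–Martin oxidation gives the α-methyl aldehyde under non-epimerising conditions.

Step 17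
Reactants: 25 aldehyde
Product: 26 ethyl (2Z,4R,6S)-7-acetoxy-2,4,6-trimethylhept-2-enoate
Conditions: ethyl 2-[bis(2,2,2-trifluoroethoxy)phosphoryl]propanoate, KN(SiMe3)2, 18-crown-6, THF, −78 °C
Reagents that add atoms: ethyl 2-[bis(2,2,2-trifluoroethoxy)phosphoryl]propanoate, CCOC(=O)C(C)P(=O)(OCC(F)(F)F)OCC(F)(F)F
Why: Still–Gennari olefination under kinetic control gives the (Z)-2-methyl enoate, the geometry needed for the ring alkene of the target.

Step 18
Reactants: 26 acetoxy enoate
Product: 27 ethyl (2Z,4R,6S)-7-hydroxy-2,4,6-trimethylhept-2-enoate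
Conditions: K2CO3 (0.2 equiv), EtOH, 0 °C → rt
Reagents that add atoms: none
Why: Base-catalysed transesterification removes the acetate and keeps the ethyl ester, while the α-methyl (Z)-enoate is too poor an acceptor for oxa-Michael closure.

Step 19
Reactants: 27 hydroxy enoate
Product: 28 ethyl (2Z,4R,6S)-2,4,6-trimethyl-7-oxohept-2-enoate
Conditions: Dess–Martin periodinane, pyridine, CH2Cl2, 0 °C → rt
Reagents that add atoms: none
Why: Dess–Martin oxidation of the primary alcohol gives the aldehyde without epimerisation.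

Step 20
Reactants: 28 aldehyde
Product: 29 ethyl (2Z,4R,6S)-2,4,6-trimethylocta-2,7-dienoate
Conditions: Ph3PCH3Br, KN(SiMe3)2, THF, −78 → 0 °C
Reagents that add atoms: methyltriphenylphosphonium bromide, C[P+](c1ccccc1)(c1ccccc1)c1ccccc1.[Br-]
Why: Wittig methylenation at low temperature installs the terminal alkene without epimerising the α-methyl centre or touching the enoate.

Step 21
Reactants: 29 dienoate
Product: 30 (2Z,4R,6S)-2,4,6-trimethylocta-2,7-dien-1-ol
Conditions: i-Bu2AlH (2.2 equiv), CH2Cl2, −78 °C; aqueous work-up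
Reagents that add atoms: none
Why: Hydride 1,2-reduction of the enoate gives the (Z)-allylic alcohol with the geometry retained.

Step 22
Reactants: 30 dienol
Product: 31 (2Z,4R,6S)-2,4,6-trimethylocta-2,7-dienal (fragment B)
Conditions: MnO2 (activated, excess), CH2Cl2, rt; use at once
Reagents that add atoms: none
Why: MnO2 allylic oxidation is neutral, so the (Z)-enal forms without isomerisation.

Step 23
Reactants: 21 methyl tetronate (fragment A); 31 dienal (fragment B)
Product: 33 (5S,6S,9S)-8-(TBSOCH2)-3-[(2Z,4R,6S)-1-hydroxy-2,4,6-trimethylocta-2,7-dien-1-yl]-4-methoxy-9-methyl-6-(prop-2-en-1-yl)-1-oxaspiro[4.5]deca-3,7-dien-2-one (both carbinol epimers), via 3-lithiotetronate 32 (not isolated)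
Conditions: LiN(i-Pr)2 (1.1 equiv), THF, −78 °C; then 31, −78 °C; aqueous work-up
Reagents that add atoms: LiN(i-Pr)2, CC(C)N([Li])C(C)C (its lithium stays only in 32)
Why: Directed C3 lithiation of the methyl tetronate and 1,2-addition of the vinyllithium to the enal join the fragments, and the carbinol epimers converge in step 24.

Step 24
Reactants: 33 carbinol
Product: 34 (5S,6S,9S)-8-(TBSOCH2)-4-methoxy-9-methyl-6-(prop-2-en-1-yl)-3-[(2Z,4R,6S)-2,4,6-trimethylocta-2,7-dienoyl]-1-oxaspiro[4.5]deca-3,7-dien-2-one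
Conditions: Dess–Martin periodinane, pyridine, CH2Cl2, 0 °C
Reagents that add atoms: none
Why: Dess–Martin oxidation of the doubly allylic alcohol gives the 3-acyl tetronate with the (Z)-enone intact.

Step 25
Reactants: 34 acyclic diene
Product: 35 macrocyclic triene (13-membered carbocycle; new CH=CH between the former allyl and vinyl CH, E/Z mixture; otherwise as 36)
Conditions: second-generation Hoveyda–Grubbs catalyst RuCl2(H2IMes)(=CH-C6H4-2-O-i-Pr) (10 mol %), CH2Cl2 (0.5 mM), 40 °C
Reagents that add atoms: none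
Why: Ring-closing metathesis of the two monosubstituted alkenes at high dilution closes the 13-membered ring with loss of ethene, while the trisubstituted enone and ring alkenes are inert and the phosphine-free catalyst avoids enone isomerisation.

Step 26
Reactants: 35 macrocyclic triene
Product: 36 tetronate O-methyl ether and TBS ether of the saturated macrocycle (target skeleton with 4-OMe and CH2OTBS in place of CO2H)
Conditions: H2 (1 atm), RhCl(PPh3)3 (20 mol %), benzene, rt
Reagents that add atoms: none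
Why: Homogeneous hydrogenation reduces the 1,2-disubstituted alkene much faster than the trisubstituted conjugated enone, the trisubstituted cyclohexene and the tetrasubstituted tetronate alkene.

Step 27
Reactants: 36 TBS ether
Product: 37 primary allylic alcohol (as 36 with CH2OH)
Conditions: HF·pyridine, pyridine/THF, 0 °C → rt
Reagents that add atoms: none
Why: Buffered fluoride desilylation frees the alcohol without base that could isomerise the enone.

Step 28
Reactants: 37 allylic alcohol
Product: 38 ring enal (as 36 with CHO)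
Conditions: MnO2 (activated, excess), CH2Cl2, rt
Reagents that add atoms: none
Why: MnO2 allylic oxidation stops cleanly at the conjugated aldehyde.

Step 29
Reactants: 38 enal
Product: 39 tetronate O-methyl ether of the target (as 36 with CO2H)
Conditions: NaClO2, NaH2PO4, 2-methylbut-2-ene, t-BuOH/H2O, 0 °C → rt
Reagents that add atoms: sodium chlorite, [Na+].[O-]Cl=O
Why: Pinnick oxidation converts the enal into the acid while the scavenger removes HOCl, so no alkene is touched.

Step 30
Reactants: 39 methyl ether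
Product: 40 target
Conditions: LiCl (10 equiv), DMSO, 50 °C; dilute aq. HCl work-up
Reagents that add atoms: none
Why: SN2 demethylation of the vinylogous methyl ester by chloride frees the 3-acyltetronic acid, and the much less acidic CO2H stays protonated and is not methylated.

**Compound list**
1 | allyl bromide | C=CCBr | starting material
2 | ethynylmagnesium bromide | C#C[Mg]Br | starting material
3 | pent-1-en-4-yne | C=CCC#C | intermediate
4 | (1E)-penta-1,4-dien-1-ylzirconocene chloride | C=CC/C=C/[Zr](Cl)(C1C=CC=C1)C1C=CC=C1 | intermediate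
5 | (1E)-1-iodopenta-1,4-diene | C=CC/C=C/I | intermediate
6 | ethyl but-2-ynoate | CC#CC(=O)OCC | starting material
7 | ethyl (2E)-2-(tributylstannyl)but-2-enoate | C/C=C(/[Sn](CCCC)(CCCC)CCCC)C(=O)OCC | intermediate
8 | (2E)-2-(tributylstannyl)but-2-en-1-ol | C/C=C(/[Sn](CCCC)(CCCC)CCCC)CO | intermediate
9 | tert-butyldimethyl{[(2E)-2-(tributylstannyl)but-2-en-1-yl]oxy}silane | C/C=C(/[Sn](CCCC)(CCCC)CCCC)CO[Si](C)(C)C(C)(C)C | intermediate
10 | tert-butyl{[(2Z,3E)-2-ethylidenehepta-3,6-dien-1-yl]oxy}dimethylsilane | C/C=C(/C=C/CC=C)CO[Si](C)(C)C(C)(C)C | intermediate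
11 | (4S)-4-benzyl-1,3-oxazolidin-2-one | O=C1N[C@@H](Cc2ccccc2)CO1 | starting material
12 | acryloyl chloride | C=CC(=O)Cl | starting material
13 | bromomagnesium salt of 11 (N-magnesiated) | O=C1N([Mg]Br)[C@@H](Cc2ccccc2)CO1 | intermediate
14 | (4S)-3-acryloyl-4-benzyl-1,3-oxazolidin-2-one | C=CC(=O)N1[C@@H](Cc2ccccc2)COC1=O | intermediate
15 | (4S)-4-benzyl-3-{[(1R,2S,5S)-4-(TBSOCH2)-5-methyl-2-(prop-2-en-1-yl)cyclohex-3-en-1-yl]carbonyl}-1,3-oxazolidin-2-one | C=CC[C@H]1C=C(CO[Si](C)(C)C(C)(C)C)[C@@H](C)C[C@H]1C(=O)N2[C@@H](Cc3ccccc3)COC2=O | intermediate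
16 | methyl (1R,2S,5S)-4-(TBSOCH2)-5-methyl-2-(prop-2-en-1-yl)cyclohex-3-ene-1-carboxylate | C=CC[C@H]1C=C(CO[Si](C)(C)C(C)(C)C)[C@@H](C)C[C@H]1C(=O)OC | intermediate
17 | potassium enolate of 16 | C=CC[C@H]1C=C(CO[Si](C)(C)C(C)(C)C)[C@@H](C)CC1=C([O-])OC.[K+] | intermediate
18 | methyl (1S,2S,5S)-4-(TBSOCH2)-1-hydroxy-5-methyl-2-(prop-2-en-1-yl)cyclohex-3-ene-1-carboxylate | C=CC[C@H]1C=C(CO[Si](C)(C)C(C)(C)C)[C@@H](C)C[C@@]1(O)C(=O)OC | intermediate
19 | methyl (1S,2S,5S)-1-acetoxy-4-(TBSOCH2)-5-methyl-2-(prop-2-en-1-yl)cyclohex-3-ene-1-carboxylate | C=CC[C@H]1C=C(CO[Si](C)(C)C(C)(C)C)[C@@H](C)C[C@@]1(OC(C)=O)C(=O)OC | intermediate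
20 | (5S,6S,9S)-8-(TBSOCH2)-4-hydroxy-9-methyl-6-(prop-2-en-1-yl)-1-oxaspiro[4.5]deca-3,7-dien-2-one | C=CC[C@H]1C=C(CO[Si](C)(C)C(C)(C)C)[C@@H](C)C[C@]12OC(=O)C=C2O | intermediate
21 | (5S,6S,9S)-8-(TBSOCH2)-4-methoxy-9-methyl-6-(prop-2-en-1-yl)-1-oxaspiro[4.5]deca-3,7-dien-2-one (fragment A) | C=CC[C@H]1C=C(CO[Si](C)(C)C(C)(C)C)[C@@H](C)C[C@]12OC(=O)C=C2OC | intermediate
22 | meso-2,4-dimethylglutaric anhydride, (3R,5S)-3,5-dimethyloxane-2,6-dione | O=C1[C@H](C)C[C@H](C)C(=O)O1 | starting material
23 | (2R,4S)-2,4-dimethylpentane-1,5-diol (meso) | OC[C@H](C)C[C@H](C)CO | intermediate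
24 | (2R,4S)-5-acetoxy-2,4-dimethylpentan-1-ol | OC[C@H](C)C[C@H](C)COC(C)=O | intermediate
25 | (2S,4R)-2,4-dimethyl-5-oxopentyl acetate | O=C[C@H](C)C[C@H](C)COC(C)=O | intermediate
26 | ethyl (2Z,4R,6S)-7-acetoxy-2,4,6-trimethylhept-2-enoate | CCOC(=O)/C(C)=C\[C@H](C)C[C@H](C)COC(C)=O | intermediate
27 | ethyl (2Z,4R,6S)-7-hydroxy-2,4,6-trimethylhept-2-enoate | CCOC(=O)/C(C)=C\[C@H](C)C[C@H](C)CO | intermediate
28 | ethyl (2Z,4R,6S)-2,4,6-trimethyl-7-oxohept-2-enoate | CCOC(=O)/C(C)=C\[C@H](C)C[C@H](C)C=O | intermediate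
29 | ethyl (2Z,4R,6S)-2,4,6-trimethylocta-2,7-dienoate | CCOC(=O)/C(C)=C\[C@H](C)C[C@H](C)C=C | intermediate
30 | (2Z,4R,6S)-2,4,6-trimethylocta-2,7-dien-1-ol | OC/C(C)=C\[C@H](C)C[C@H](C)C=C | intermediate
31 | (2Z,4R,6S)-2,4,6-trimethylocta-2,7-dienal (fragment B) | O=C/C(C)=C\[C@H](C)C[C@H](C)C=C | intermediate
32 | C3-lithio derivative of 21 | C=CC[C@H]1C=C(CO[Si](C)(C)C(C)(C)C)[C@@H](C)C[C@]12OC(=O)C([Li])=C2OC | intermediate
33 | (5S,6S,9S)-8-(TBSOCH2)-3-[(2Z,4R,6S)-1-hydroxy-2,4,6-trimethylocta-2,7-dien-1-yl]-4-methoxy-9-methyl-6-(prop-2-en-1-yl)-1-oxaspiro[4.5]deca-3,7-dien-2-one (carbinol epimers) | C=CC[C@H]1C=C(CO[Si](C)(C)C(C)(C)C)[C@@H](C)C[C@]12OC(=O)C(C(O)/C(C)=C\[C@H](C)C[C@H](C)C=C)=C2OC | intermediate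
34 | (5S,6S,9S)-8-(TBSOCH2)-4-methoxy-9-methyl-6-(prop-2-en-1-yl)-3-[(2Z,4R,6S)-2,4,6-trimethylocta-2,7-dienoyl]-1-oxaspiro[4.5]deca-3,7-dien-2-one | C=CC[C@H]1C=C(CO[Si](C)(C)C(C)(C)C)[C@@H](C)C[C@]12OC(=O)C(C(=O)/C(C)=C\[C@H](C)C[C@H](C)C=C)=C2OC | intermediate
35 | macrocyclic triene: 36 with CH=CH (E/Z mixture) between the two CH2 groups next to the side-chain CH(CH3) | C/C1=C/[C@H](C)C[C@H](C)C=CC[C@H]2C=C(CO[Si](C)(C)C(C)(C)C)[C@@H](C)C[C@]23OC(=O)C(C1=O)=C3OC | intermediate
36 | target skeleton with 4-OMe on the tetronate and CH2OTBS in place of CO2H; (Z)-enone and all five stereocentres as in the target | C/C1=C/[C@H](C)C[C@H](C)CCC[C@H]2C=C(CO[Si](C)(C)C(C)(C)C)[C@@H](C)C[C@]23OC(=O)C(C1=O)=C3OC | intermediate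
37 | as 36 with CH2OH in place of CH2OTBS | C/C1=C/[C@H](C)C[C@H](C)CCC[C@H]2C=C(CO)[C@@H](C)C[C@]23OC(=O)C(C1=O)=C3OC | intermediate
38 | as 36 with CHO in place of CH2OTBS | C/C1=C/[C@H](C)C[C@H](C)CCC[C@H]2C=C(C=O)[C@@H](C)C[C@]23OC(=O)C(C1=O)=C3OC | intermediate
39 | tetronate 4-O-methyl ether of the target | C/C1=C/[C@H](C)C[C@H](C)CCC[C@H]2C=C(C(=O)O)[C@@H](C)C[C@]23OC(=O)C(C1=O)=C3OC | intermediate
40 | target | CC1=C/[C@H](C)C[C@H](C)CCC[C@H]2C=C(C(=O)O)[C@@H](C)C[C@]23OC(=O)\C(=C\1O)C3=O | target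

**Step count**
Total: 30 steps. Longest linear sequence: 18 steps (3, 4, 5, 6, 8, 9, 10, 11, 12, 13, then 23–30, from ethyl but-2-ynoate). Fragment B takes 9 steps (14–22), the iododiene 2 steps (1–2) and the dienophile 1 step (7).

**Three steps most likely to fail, with fallbacks**

Step 8 (Diels–Alder). The risk is that regio- or endo-selectivity erodes on the trisubstituted diene, or that Et2AlCl degrades the triene. The fallback sets out from 10 and comes back at 16, replacing auxiliary and Lewis-acid control by iminium organocatalysis. Acrolein with (5S)-5-benzyl-2,2,3-trimethylimidazolidin-4-one hydrochloride (20 mol %, MeCN/H2O 95:5, 0 °C), which exposes the same Cα face as the auxiliary, gives (1R,2S,5S)-4-(TBSOCH2)-5-methyl-2-(prop-2-en-1-yl)cyclohex-3-ene-1-carbaldehyde F1. Oxidation with NaClO2/NaH2PO4/2-methylbut-2-ene gives the corresponding carboxylic acid F2, and TMSCHN2 in toluene/MeOH gives 16.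

Step 25 (ring-closing metathesis). The risk is that the ring, rich in trigonal carbons, closes slowly and the diene dimerises. The fallback sets out from 21 (with 30 as partner) and comes back at 36, closing the ring by a Nozaki–Hiyama–Kishi reaction instead of metathesis. Compound 21 is lithiated as in step 23 (giving 32) and quenched with iodine to the 3-iodotetronate F3. Cross-metathesis of F3 with 30 (3 equiv, RuCl2(H2IMes)(=CH-C6H4-2-O-i-Pr), CH2Cl2, 40 °C) joins the two chains to the allylic alcohol F4. Diimide (2-nitrobenzenesulfonohydrazide, Et3N, rt) saturates only the new disubstituted alkene to the saturated allylic alcohol F5, and MnO2 gives the (Z)-enal F6. CrCl2 with NiCl2 (cat.) in DMSO/THF at 2 mM closes the 13-membered ring between C3 of the tetronate and the aldehyde to the macrocyclic carbinol F7, and Dess–Martin oxidation gives 36.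

Step 26 (chemoselective hydrogenation). The risk is enone reduction, Z→E isomerisation by free PPh3, or a sluggish reaction. The fallback sets out from 33 and comes back at 36, running metathesis and hydrogenation one oxidation level earlier, where the trisubstituted alkene is an isolated allylic-alcohol alkene and not an enone. Ring-closing metathesis of 33 under the step 25 conditions gives the macrocyclic carbinol diene F8, RhCl(PPh3)3/H2 gives the saturated macrocyclic carbinol F9 (the same compound as F7), and Dess–Martin oxidation gives 36.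

**Further compounds**
F1 | step 8 | (1R,2S,5S)-4-(TBSOCH2)-5-methyl-2-(prop-2-en-1-yl)cyclohex-3-ene-1-carbaldehyde | C=CC[C@H]1C=C(CO[Si](C)(C)C(C)(C)C)[C@@H](C)C[C@H]1C=O
F2 | step 8 | (1R,2S,5S)-4-(TBSOCH2)-5-methyl-2-(prop-2-en-1-yl)cyclohex-3-ene-1-carboxylic acid | C=CC[C@H]1C=C(CO[Si](C)(C)C(C)(C)C)[C@@H](C)C[C@H]1C(=O)O
F3 | step 25 | (5S,6S,9S)-8-(TBSOCH2)-3-iodo-4-methoxy-9-methyl-6-(prop-2-en-1-yl)-1-oxaspiro[4.5]deca-3,7-dien-2-one | C=CC[C@H]1C=C(CO[Si](C)(C)C(C)(C)C)[C@@H](C)C[C@]12OC(=O)C(I)=C2OC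
F4 | step 25 | cross-metathesis product of F3 and 30 (allylic alcohol, E/Z at the new CH=CH) | OC/C(C)=C\[C@H](C)C[C@H](C)C=CC[C@H]1C=C(CO[Si](C)(C)C(C)(C)C)[C@@H](C)C[C@]12OC(=O)C(I)=C2OC
F5 | step 25 | F4 with the new CH=CH saturated | OC/C(C)=C\[C@H](C)C[C@H](C)CCC[C@H]1C=C(CO[Si](C)(C)C(C)(C)C)[C@@H](C)C[C@]12OC(=O)C(I)=C2OC
F6 | step 25 | (Z)-enal from F5 | O=C/C(C)=C\[C@H](C)C[C@H](C)CCC[C@H]1C=C(CO[Si](C)(C)C(C)(C)C)[C@@H](C)C[C@]12OC(=O)C(I)=C2OC
F7 | step 25 | macrocyclic carbinol (36 with CH(OH) in place of the enone C=O, epimers) | C/C1=C/[C@H](C)C[C@H](C)CCC[C@H]2C=C(CO[Si](C)(C)C(C)(C)C)[C@@H](C)C[C@]23OC(=O)C(C1O)=C3OC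
F8 | step 26 | macrocyclic carbinol diene (35 with CH(OH) in place of the enone C=O, epimers) | C/C1=C/[C@H](C)C[C@H](C)C=CC[C@H]2C=C(CO[Si](C)(C)C(C)(C)C)[C@@H](C)C[C@]23OC(=O)C(C1O)=C3OC
F9 | step 26 | saturated macrocyclic carbinol (identical to F7) | C/C1=C/[C@H](C)C[C@H](C)CCC[C@H]2C=C(CO[Si](C)(C)C(C)(C)C)[C@@H](C)C[C@]23OC(=O)C(C1O)=C3OC
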